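## Analysis of the target

The target 18 is a depside, methyl 4-{[2,4-dihydroxy-6-(2-oxononyl)benzoyl]oxy}-2-hydroxy-6-(2-oxononyl)benzoate. Two resorcylate rings of the same substitution pattern are joined by an aryl ester between the C1 carboxyl of ring A (the acyl ring) and O-4 of ring B (the methyl benzoate ring). Each ring carries the carbonyl carbon on C1, oxygen on C2 and C4, hydrogen on C3 and C5 and a CH2–CO–heptyl chain on C6. There is no stereocentre, so the problem is one of connectivity and chemoselectivity. The sensitive groups are the aryl ester, which is an activated acyl donor, the two aryl-CH2 ketones, whose enols lie next to an ester and can lactonise or condense, and three phenols, two of them chelated to an ortho carbonyl. The difficulty of a classical approach is that the ring A acid is a 2,6-disubstituted benzoic acid, slow to esterify with a phenol, and that the phenols of the two rings must be told apart and protected. The plan rests on one feature: in each ring C1 and C6 are adjacent carbons bearing a carbonyl and a CH2 group, which are the two carbons of a 2-alkynoate triple bond, while C2 to C5 with oxygen on C2 and C4 map onto a 1,3-bis(silyloxy)-1,3-diene. Ring A can therefore be grown on an ester of ring B, so that the depside C–O bond is made from an unhindered alkynoic acid, and ring B comes from the same annulation on the methyl ester.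

## Retrosynthetic reasoning

**18 to 17.** The last operation only removes masks. In 17 the two ketones are dioxolane ketals and the three phenols are trimethylsilyl ethers. No skeletal bond is cut. The ketones stay hidden until the end because an aryl-CH2 ketone ortho to an ester can enolise and lactonise onto that ester. The silyl ethers are what the ring-forming step delivers. The forward reaction must cleave three Si–O bonds and two ketals with dilute acid and leave the depside ester alone.

**17 to 14 and 10.** Ring A is cut at C1–C2 and at C5–C6. The two-carbon piece, C1 and C6 with the ester carbon and the CH2 chain, is the triple bond of the aryl ynoate 14. The four-carbon piece, C2 to C5 with both oxygens, is the diene 10. Cutting here and not at the depside C–O bond means the ester is already in place before the hindered arene exists, and ring A arrives at the arene oxidation level with its full masked side chain. The forward reaction must join the unsubstituted terminus of 10 to the ynoate β-carbon and the silyloxy-bearing terminus to the α-carbon. The bicyclic adduct 16 must then lose its gem-dimethyl bridge to become aromatic. The chelated phenol of 14 could protonate or desilylate 10, so it is silylated in the flask to 15 before the diene is added.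

**14 to 13 and 8.** The aryl ester C–O bond is cut. In 13 the 4-hydroxyl is free and the 2-hydroxyl is tied up in a hydrogen bond to the methyl ester, and 8 is an unhindered acid. The forward reaction must acylate O-4 only, without conjugate addition to the triple bond and without shifting it to an allene.

**13 to 7 and 10.** Ring B is cut at C1–C2 and C5–C6 in the same way as ring A. The methyl ynoate 7 and the diene 10 give the bicyclic adduct 11, then the bis(silyl ether) 12, and desilylation gives 13. The forward reaction is the same annulation, here on a simple methyl ester.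

**8 to 7.** The acid is traced to its own methyl ester; only the acyl C–OMe bond is exchanged for C–OH. One acylated acetylide thus supplies both rings. The acid, which is strong enough to threaten its own ketal, is released only shortly before it is needed. The forward reaction must cleave the ester with hydroxide at low temperature without adding to the triple bond.

**7 to 5.** The bond between the sp carbon and the ester carbonyl carbon is cut. The nucleophile is the lithium acetylide 6, formed from the dibromoalkene 5, and the electrophile is a chloroformate.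

**5 to 4, 3, 1 and 2.** The dibromoalkene is a one-carbon homologation of aldehyde 4, which is the half-reduced form of ester 3, the ketal of the β-keto ester 1 with diol 2. The ketal is installed first because a free ketone β to the alkyne would make the intervening CH2 doubly activated and prone to allene formation.

**10 to 9.** The two O–Si bonds are cut. Dimedone 9 is symmetrical, so double enol silylation can give only one diene.

## Alternatives that were turned down

**Alternative 1:** Ring B would be cut at C1–C6 and C2–C3, back to the enone A1, (E)-5-(2-heptyl-1,3-dioxolan-2-yl)pent-3-en-2-one (one Wittig step from 4), and dimethyl malonate A2. A methoxide base would add A2 to the β-carbon of A1, and the methyl ketone enolate would then close onto a malonate ester. This gives the racemic trans cyclohexane-1,3-dione A3, methyl 6-[(2-heptyl-1,3-dioxolan-2-yl)methyl]-2,4-dioxocyclohexane-1-carboxylate, which a later dehydrogenation would turn into 13.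
- For it: cheap reagents, ambient temperature, and connectivity that leaves no regiochemical question. On these points it is at least as strong as the cycloaddition used for 13, which needs a sealed tube at 150 °C.
- Against it: A3 is two hydrogens short of the arene. Dehydrogenating a 2-carbomethoxy cyclohexane-1,3-dione needs halogenation and elimination or a strong oxidant, which suits neither the ketal nor the activated benzylic CH2. Under the basic annulation conditions A1 can also lose a γ-proton to an extended enolate that expels a ketal oxygen. Its two stereocentres are made only to be destroyed.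
- Comparison: it supplies ring B only. Ring A would still have to be built, protected and joined as a 2,6-disubstituted benzoic acid. The chosen strategy gives the arene oxidation level directly, uses one ring-forming method for both rings, and makes the ester bond before ring A exists.

**Alternative 2:** No ring would be formed. The arene would be cut at the aryl–CH2 bond on C6 and the aryl–carbonyl bond on C1, back to the aryne precursor A4, 3,5-bis(benzyloxy)-2-(trimethylsilyl)phenyl trifluoromethanesulfonate, and A2. Fluoride ion would release the aryne from A4. The malonate anion would add at the aryne carbon remote from the flanking benzyloxy group, and the aryl anion would attack an ester carbonyl and fragment. The net insertion into a C–C bond of A2 gives dimethyl 3,5-bis(benzyloxy)homophthalate A5.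
- For it: room temperature, two C–C bonds in one operation, regiocontrol by the flanking oxygen, and phenols that arrive as benzyl ethers removable by neutral hydrogenolysis. In mildness and in robustness of the protecting groups it is stronger than the thermal step chosen here.
- Against it: A5 carries CH2–CO2Me where the target needs CH2–CO–heptyl. Each ring would need the aliphatic ester told apart from the aromatic one and converted to a heptyl ketone by controlled mono-addition, about three steps per ring, with the new ketone lying beside an ester onto which it can lactonise. A4 itself needs four to five steps from a trioxygenated benzene. The depside bond must still be made from the hindered ring A acid.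
- Comparison: the route would be about twice as long. The chosen strategy brings ring, oxygen pattern and the complete masked side chain together in one step per ring.

**Alternative 3:** Ring A would be cut at C1–C6 only, back to the open-chain aryl ester A6, methyl 4-{[8-(2-heptyl-1,3-dioxolan-2-yl)-3,5,7-trioxooctanoyl]oxy}-6-[(2-heptyl-1,3-dioxolan-2-yl)methyl]-2-hydroxybenzoate, the ester of 13 with a 3,5,7-triketo acid. Mild base and then acid would make C2 of the chain attack the C7 ketone, and dehydration would give the resorcylate A7, methyl 4-({2-[(2-heptyl-1,3-dioxolan-2-yl)methyl]-4,6-dihydroxybenzoyl}oxy)-6-[(2-heptyl-1,3-dioxolan-2-yl)methyl]-2-hydroxybenzoate, the bis(dioxolane) ketal of the target.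
- For it: it follows the biosynthetic logic, runs near room temperature, keeps the same ester-first order as the chosen plan, and A7 needs only ketal hydrolysis with no silyl groups. In mildness and in closeness of its product to the target it is as strong as or stronger than the chosen key step.
- Against it: A6 is a tetracarbonyl chain with several enolisable methylene groups and an aryloxide leaving group at its end. Attack of C6 on the ester carbon (Claisen mode) and attack of the C5 enol oxygen on it (pyranone formation) both expel 13, and an aryl ester favours these modes more than an alkyl ester would. The C8 methylene next to the ketal is a further enolisation site beside the C7 ketone. A6 would have to be assembled by polyanion acylation or acylketene trapping, three to five steps that an aryl ester and a free phenol tolerate poorly.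
- Comparison: the chosen strategy places C1 and C6 in one alkyne from the start. There is one reaction manifold, the regiochemistry rests on orbital polarisation and not on a choice among enolates, and 7, 8 and 10 serve both rings.

Key step: step 9

Assumption: 1, 2 and 9 are taken as purchasable. The chelated ring B phenol of 14 is capped as a trimethylsilyl ether in the flask in step 9, so the key-step product 17 carries three silyl ethers; all three are removed in step 10.

## Route

**Step 1**
Reactants: 1 methyl 3-oxodecanoate; 2 ethylene glycol
Product: 3 methyl 2-(2-heptyl-1,3-dioxolan-2-yl)acetate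
Conditions: 2 (3 equiv), p-TsOH·H2O (5 mol%), toluene, reflux, Dean–Stark trap
Reagents that add atoms: none
Why: Acid-catalysed ketalisation of the ketone of a β-keto ester with azeotropic removal of water; the ester carbonyl does not ketalise. The ketal removes the enolisable 1,3-dicarbonyl unit before any alkyne is introduced.

**Step 2**
Reactants: 3 methyl 2-(2-heptyl-1,3-dioxolan-2-yl)acetate
Product: 4 2-(2-heptyl-1,3-dioxolan-2-yl)acetaldehyde
Conditions: i-Bu2AlH (1.1 equiv), CH2Cl2, −78 °C; MeOH, then aq. KNaC4H4O6 (potassium sodium tartrate)
Reagents that add atoms: none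
Why: Partial reduction of an ester with i-Bu2AlH; at −78 °C the tetrahedral aluminium hemiacetal, held by chelation to a ketal oxygen, should persist and release the aldehyde only on work-up. The aldehyde is used without storage.

**Step 3**
Reactants: 4 2-(2-heptyl-1,3-dioxolan-2-yl)acetaldehyde
Product: 5 2-(3,3-dibromoprop-2-en-1-yl)-2-heptyl-1,3-dioxolane
Conditions: CBr4 (2 equiv), PPh3 (4 equiv), CH2Cl2, 0 °C; then 4, Et3N (1 equiv), 0 °C
Reagents that add atoms: carbon tetrabromide, BrC(Br)(Br)Br
Why: First stage of the Corey–Fuchs sequence, a Wittig reaction of the dibromomethylene ylide with the aldehyde. The amine buffers traces of HBr so that the ketal should survive.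

**Step 4**
Reactants: 5 2-(3,3-dibromoprop-2-en-1-yl)-2-heptyl-1,3-dioxolane
Product: 7 methyl 4-(2-heptyl-1,3-dioxolan-2-yl)but-2-ynoate, via lithium acetylide 6 (not isolated)
Conditions: n-BuLi (2.1 equiv), THF, −78 °C; then ClCO2Me (1.5 equiv), −78 → 0 °C
Reagents that add atoms: methyl chloroformate, COC(=O)Cl
Why: Second stage of the Corey–Fuchs sequence: bromine–lithium exchange, elimination with 1,2-shift (Fritsch–Buttenberg–Wiechell type) and deprotonation give the lithium acetylide 6, which is acylated at carbon by the chloroformate. The ester is made on a scale that supplies both step 5 and step 7.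

**Step 5**
Reactants: 7 methyl 4-(2-heptyl-1,3-dioxolan-2-yl)but-2-ynoate
Product: 8 4-(2-heptyl-1,3-dioxolan-2-yl)but-2-ynoic acid
Conditions: LiOH·H2O (1.5 equiv), THF/H2O (3:1), 0 °C; cold 1 M HCl to pH 3, Et2O, rapid extraction
Reagents that add atoms: lithium hydroxide, [Li+].[OH-]
Why: Saponification of a methyl 2-alkynoate by acyl substitution with hydroxide; the triple bond activates the ester so that it should cleave at 0 °C, and the carboxylate formed is no longer an acceptor for conjugate addition. The brief cold acidification in a two-phase system should leave the dioxolane intact, and the acid is used at once in step 8.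

**Step 6**
Reactants: 9 dimedone (5,5-dimethylcyclohexane-1,3-dione)
Product: 10 5,5-dimethyl-1,3-bis(trimethylsilyloxy)cyclohexa-1,3-diene
Conditions: Me3SiOTf (2.2 equiv), Et3N (3 equiv), Et2O, 0 °C → rt; hexane extraction, distillation
Reagents that add atoms: trimethylsilyl trifluoromethanesulfonate, C[Si](C)(C)OS(=O)(=O)C(F)(F)F
Why: Soft enolisation and double O-silylation of a 1,3-diketone. The second silylation passes through a symmetrical 1,3-bis(silyloxy)allyl cation, and loss of a proton from either flanking CH2 gives the same diene.

**Step 7**
Reactants: 7 methyl 4-(2-heptyl-1,3-dioxolan-2-yl)but-2-ynoate; 10 5,5-dimethyl-1,3-bis(trimethylsilyloxy)cyclohexa-1,3-diene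
Product: 13 methyl 2,4-dihydroxy-6-[(2-heptyl-1,3-dioxolan-2-yl)methyl]benzoate, via bicyclic adduct 11 (not isolated), via bis(silyl ether) 12 (not isolated)
Conditions: 10 (2.5 equiv), toluene, 150 °C, sealed tube; then K2CO3 (10 mol%), MeOH, 0 °C
Reagents that add atoms: none
Why: Diels–Alder addition of the silyloxydiene to the ynoate followed by retro-Diels–Alder loss of 2-methylpropene (Alder–Rickert sequence) builds ring B with C1–C2 and C5–C6 as the new bonds. The unsubstituted diene terminus bonds to the ynoate β-carbon, which places the ester between the oxygen and the side chain. Catalytic methanolysis then removes both aryl silyl ethers and leaves the ketal untouched.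

**Step 8**
Reactants: 13 methyl 2,4-dihydroxy-6-[(2-heptyl-1,3-dioxolan-2-yl)methyl]benzoate; 8 4-(2-heptyl-1,3-dioxolan-2-yl)but-2-ynoic acid
Product: 14 methyl 4-{[4-(2-heptyl-1,3-dioxolan-2-yl)but-2-ynoyl]oxy}-6-[(2-heptyl-1,3-dioxolan-2-yl)methyl]-2-hydroxybenzoate
Conditions: DCC (1.1 equiv), DMAP (5 mol%), CH2Cl2, 0 °C
Reagents that add atoms: none
Why: Steglich esterification of a phenol with an unhindered 2-alkynoic acid. The 4-hydroxyl reacts because the 2-hydroxyl is locked in a hydrogen bond to the ester carbonyl. Low temperature and a catalytic amount of DMAP limit conjugate addition and alkyne-to-allene isomerisation.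

**Step 9**
Reactants: 14 methyl 4-{[4-(2-heptyl-1,3-dioxolan-2-yl)but-2-ynoyl]oxy}-6-[(2-heptyl-1,3-dioxolan-2-yl)methyl]-2-hydroxybenzoate; 10 5,5-dimethyl-1,3-bis(trimethylsilyloxy)cyclohexa-1,3-diene
Product: 17 methyl 4-({2-[(2-heptyl-1,3-dioxolan-2-yl)methyl]-4,6-bis(trimethylsilyloxy)benzoyl}oxy)-6-[(2-heptyl-1,3-dioxolan-2-yl)methyl]-2-(trimethylsilyloxy)benzoate, via ring B silyl ether 15 (not isolated), via bicyclic adduct 16 (not isolated)
Conditions: N,O-bis(trimethylsilyl)acetamide (1.2 equiv), toluene, 60 °C, then volatiles removed in vacuo; 10 (3 equiv), toluene, 150 °C, sealed tube; concentration, crude product carried on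
Reagents that add atoms: N,O-bis(trimethylsilyl)acetamide, CC(O[Si](C)(C)C)=N[Si](C)(C)C
Why: The chelated ring B phenol is first capped as its trimethylsilyl ether 15 so that it cannot protonate or desilylate the diene. The electron-rich diene 10 then adds to the electron-poor triple bond of 15 in a thermal, concerted but asynchronous [4+2] cycloaddition; this forms the ring A C5–C6 bond (unsubstituted diene terminus to the ynoate β-carbon) and the C1–C2 bond (silyloxy-bearing terminus to the α-carbon) and gives the bicyclo[2.2.2]octadiene 16. A retro-[4+2] step expels the saturated CH2–CMe2 bridge as 2-methylpropene, the only bridge whose loss leaves a benzene ring, so ring A is closed by intermolecular cycloaddition followed by cycloreversion and not by cyclisation of a chain. The closest known reaction type is the Alder–Rickert sequence of 2-alkynoate esters and ynolides with this same diene, which gives 6-substituted 2,4-bis(silyloxy)benzoates. No stereocentre remains, since the two bridgehead centres of 16 form as a racemate and are lost on aromatisation. The step needs regioselectivity, and matched polarisation should secure it: both silyloxy groups raise the HOMO coefficient at the unsubstituted diene terminus and the ester puts the largest LUMO coefficient on the ynoate β-carbon, so the ester carbon ends up between a silyloxy group and the CH2 chain. The step also needs the aryl ester to survive, which the neutral, aprotic, base-free medium should allow. The aryl ester lowers the LUMO of the dienophile relative to the methyl ester of step 7, which should offset the larger size of the substrate.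

**Step 10**
Reactants: 17 methyl 4-({2-[(2-heptyl-1,3-dioxolan-2-yl)methyl]-4,6-bis(trimethylsilyloxy)benzoyl}oxy)-6-[(2-heptyl-1,3-dioxolan-2-yl)methyl]-2-(trimethylsilyloxy)benzoate
Product: 18 methyl 4-{[2,4-dihydroxy-6-(2-oxononyl)benzoyl]oxy}-2-hydroxy-6-(2-oxononyl)benzoate (CNP0110390.0)
Conditions: 1 M aq. HCl/THF (1:4), 0 °C → rt; NaHCO3 wash
Reagents that add atoms: water, O
Why: Acid hydrolysis cleaves the three aryl silyl ethers at once and then the two dioxolanes through oxocarbenium ions. Dilute acid at room temperature should not hydrolyse the depside or the methyl ester, and the ketones appear only in this last step. The bicarbonate wash also removes dimedone formed from excess diene.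

## Compound list

1 | methyl 3-oxodecanoate | CCCCCCCC(=O)CC(=O)OC | starting material
2 | ethylene glycol | OCCO | starting material
3 | methyl 2-(2-heptyl-1,3-dioxolan-2-yl)acetate | CCCCCCCC1(CC(=O)OC)OCCO1 | intermediate
4 | 2-(2-heptyl-1,3-dioxolan-2-yl)acetaldehyde | CCCCCCCC1(CC=O)OCCO1 | intermediate
5 | 2-(3,3-dibromoprop-2-en-1-yl)-2-heptyl-1,3-dioxolane | CCCCCCCC1(CC=C(Br)Br)OCCO1 | intermediate
6 | [3-(2-heptyl-1,3-dioxolan-2-yl)prop-1-yn-1-yl]lithium (formed in the flask) | [Li]C#CCC1(CCCCCCC)OCCO1 | intermediate
7 | methyl 4-(2-heptyl-1,3-dioxolan-2-yl)but-2-ynoate | CCCCCCCC1(CC#CC(=O)OC)OCCO1 | intermediate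
8 | 4-(2-heptyl-1,3-dioxolan-2-yl)but-2-ynoic acid | CCCCCCCC1(CC#CC(=O)O)OCCO1 | intermediate
9 | dimedone (5,5-dimethylcyclohexane-1,3-dione) | CC1(C)CC(=O)CC(=O)C1 | starting material
10 | 5,5-dimethyl-1,3-bis(trimethylsilyloxy)cyclohexa-1,3-diene | CC1(C)CC(O[Si](C)(C)C)=CC(O[Si](C)(C)C)=C1 | intermediate
11 | methyl 3-[(2-heptyl-1,3-dioxolan-2-yl)methyl]-8,8-dimethyl-1,5-bis(trimethylsilyloxy)bicyclo[2.2.2]octa-2,5-diene-2-carboxylate (racemic; formed in the flask) | COC(=O)C1=C(CC2(CCCCCCC)OCCO2)C2C(C)(C)CC1(O[Si](C)(C)C)C=C2O[Si](C)(C)C | intermediate
12 | methyl 2-[(2-heptyl-1,3-dioxolan-2-yl)methyl]-4,6-bis(trimethylsilyloxy)benzoate (formed in the flask) | CCCCCCCC1(Cc2cc(O[Si](C)(C)C)cc(O[Si](C)(C)C)c2C(=O)OC)OCCO1 | intermediate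
13 | methyl 2,4-dihydroxy-6-[(2-heptyl-1,3-dioxolan-2-yl)methyl]benzoate | CCCCCCCC1(Cc2cc(O)cc(O)c2C(=O)OC)OCCO1 | intermediate
14 | methyl 4-{[4-(2-heptyl-1,3-dioxolan-2-yl)but-2-ynoyl]oxy}-6-[(2-heptyl-1,3-dioxolan-2-yl)methyl]-2-hydroxybenzoate | CCCCCCCC1(CC#CC(=O)Oc2cc(O)c(C(=O)OC)c(CC3(CCCCCCC)OCCO3)c2)OCCO1 | intermediate
15 | methyl 4-{[4-(2-heptyl-1,3-dioxolan-2-yl)but-2-ynoyl]oxy}-6-[(2-heptyl-1,3-dioxolan-2-yl)methyl]-2-(trimethylsilyloxy)benzoate (formed in the flask) | CCCCCCCC1(CC#CC(=O)Oc2cc(O[Si](C)(C)C)c(C(=O)OC)c(CC3(CCCCCCC)OCCO3)c2)OCCO1 | intermediate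
16 | 3-[(2-heptyl-1,3-dioxolan-2-yl)methyl]-4-(methoxycarbonyl)-5-(trimethylsilyloxy)phenyl 3-[(2-heptyl-1,3-dioxolan-2-yl)methyl]-8,8-dimethyl-1,5-bis(trimethylsilyloxy)bicyclo[2.2.2]octa-2,5-diene-2-carboxylate (racemic; formed in the flask) | COC(=O)c1c(O[Si](C)(C)C)cc(OC(=O)C2=C(CC3(CCCCCCC)OCCO3)C3C(C)(C)CC2(O[Si](C)(C)C)C=C3O[Si](C)(C)C)cc1CC1(CCCCCCC)OCCO1 | intermediate
17 | methyl 4-({2-[(2-heptyl-1,3-dioxolan-2-yl)methyl]-4,6-bis(trimethylsilyloxy)benzoyl}oxy)-6-[(2-heptyl-1,3-dioxolan-2-yl)methyl]-2-(trimethylsilyloxy)benzoate | CCCCCCCC1(Cc2cc(O[Si](C)(C)C)cc(O[Si](C)(C)C)c2C(=O)Oc2cc(O[Si](C)(C)C)c(C(=O)OC)c(CC3(CCCCCCC)OCCO3)c2)OCCO1 | intermediate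
18 | methyl 4-{[2,4-dihydroxy-6-(2-oxononyl)benzoyl]oxy}-2-hydroxy-6-(2-oxononyl)benzoate | CCCCCCCC(=O)Cc1cc(OC(=O)c2c(O)cc(O)cc2CC(=O)CCCCCCC)cc(O)c1C(=O)OC | target

## Step count and risk

Total: 10 steps. Longest linear sequence: 8 steps (steps 1, 2, 3, 4, 5, 8, 9, 10, or equally steps 1, 2, 3, 4, 7, 8, 9, 10). Step 6 (diene 10) is a side branch.

**Step 9 (key step).** The most likely failure is a slow cycloaddition. The reacting diene terminus lies next to the gem-dimethyl carbon and the ynoate β-carbon carries a branched CH2–ketal group, so desilylation or silyl migration of the diene at 150 °C may outrun the addition. Acyl transfer from the activated aryl ester is a second risk. The fallback gives up ring formation on the ester and sets out from 13, which then serves as the source of both rings, and comes back to the route at 18. Benzyl bromide and K2CO3 in DMF should give methyl 2,4-bis(benzyloxy)-6-[(2-heptyl-1,3-dioxolan-2-yl)methyl]benzoate F1. KOH in aqueous DMSO at 90 °C should cleave the hindered methyl ester to 2,4-bis(benzyloxy)-6-[(2-heptyl-1,3-dioxolan-2-yl)methyl]benzoic acid F2. Neutral chlorination with 1-chloro-N,N,2-trimethylprop-1-en-1-amine should give 2,4-bis(benzyloxy)-6-[(2-heptyl-1,3-dioxolan-2-yl)methyl]benzoyl chloride F3. Acylation of a second portion of 13 at O-4 (Et3N, DMAP, CH2Cl2) should give methyl 4-({2,4-bis(benzyloxy)-6-[(2-heptyl-1,3-dioxolan-2-yl)methyl]benzoyl}oxy)-6-[(2-heptyl-1,3-dioxolan-2-yl)methyl]-2-hydroxybenzoate F4. Dilute HCl in THF should release the ketones to give methyl 4-{[2,4-bis(benzyloxy)-6-(2-oxononyl)benzoyl]oxy}-2-hydroxy-6-(2-oxononyl)benzoate F5, and hydrogenolysis (H2, Pd/C, EtOAc) should give 18 under neutral conditions.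

**Step 8.** Three things may go wrong: base-triggered shift of the triple bond to the allenoate, conjugate addition of a phenoxide or of DMAP to the ynoate, and ketal loss in the rather strong acid 8 before coupling. The fallback removes the nucleophilic catalyst and the carbodiimide. It sets out from 8 and 13 and comes back at 14. Freshly made 8 is converted with 1-chloro-N,N,2-trimethylprop-1-en-1-amine in CH2Cl2 at 0 °C into 4-(2-heptyl-1,3-dioxolan-2-yl)but-2-ynoyl chloride F6, which is added to 13 and 2,6-dimethylpyridine at −40 → 0 °C to acylate O-4.

**Step 10.** Once the ketones are free under acid, enol-lactonisation of a 2-oxononyl ketone onto the neighbouring aryl ester with expulsion of the ring B phenol may compete, and conditions mild enough to avoid it may leave ketal hydrolysis incomplete. The fallback separates the two unmaskings and replaces hydrolysis by neutral ketal exchange. It sets out from 17 and comes back at 18. Buffered fluoride (Bu4NF/AcOH, THF, 0 °C) should remove the three silyl groups and give methyl 4-({2-[(2-heptyl-1,3-dioxolan-2-yl)methyl]-4,6-dihydroxybenzoyl}oxy)-6-[(2-heptyl-1,3-dioxolan-2-yl)methyl]-2-hydroxybenzoate F7. In(OTf)3 (catalytic) in acetone at room temperature should then transfer both glycol units to the solvent.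

**Step 5.** Hydroxide may add to the β-carbon of the ynoate or remove a γ-proton and shift the triple bond to the allenoate before the ester is cleaved, and the ketal may be lost during acidification. The fallback replaces ester hydrolysis by direct carboxylation. It sets out from 5 and comes back at 8. n-BuLi (2.1 equiv, THF, −78 °C) generates the acetylide 6 as in step 4, and dry CO2 should convert it into lithium 4-(2-heptyl-1,3-dioxolan-2-yl)but-2-ynoate F9. This is kept as the salt and acidified cold to pH 3 to give 8 just before step 8.

**Step 3.** The dioxolane may be lost through HBr or bromophosphonium species, or a ketal oxygen may be eliminated from the enolisable β,β-dialkoxy aldehyde. The fallback avoids the phosphorus–bromine system. It sets out from 4 and comes back at 7. Ohira–Bestmann homologation (dimethyl (1-diazo-2-oxopropyl)phosphonate, K2CO3, MeOH, 0 °C → rt) should give 2-heptyl-2-(prop-2-yn-1-yl)-1,3-dioxolane F8. n-BuLi (1.05 equiv, THF, −78 °C) converts it into the lithium acetylide 6, which is acylated with methyl chloroformate as in step 4.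

## Further compounds

F1 | step 9 | methyl 2,4-bis(benzyloxy)-6-[(2-heptyl-1,3-dioxolan-2-yl)methyl]benzoate | CCCCCCCC1(Cc2cc(OCc3ccccc3)cc(OCc3ccccc3)c2C(=O)OC)OCCO1
F2 | step 9 | 2,4-bis(benzyloxy)-6-[(2-heptyl-1,3-dioxolan-2-yl)methyl]benzoic acid | CCCCCCCC1(Cc2cc(OCc3ccccc3)cc(OCc3ccccc3)c2C(=O)O)OCCO1
F3 | step 9 | 2,4-bis(benzyloxy)-6-[(2-heptyl-1,3-dioxolan-2-yl)methyl]benzoyl chloride | CCCCCCCC1(Cc2cc(OCc3ccccc3)cc(OCc3ccccc3)c2C(=O)Cl)OCCO1
F4 | step 9 | methyl 4-({2,4-bis(benzyloxy)-6-[(2-heptyl-1,3-dioxolan-2-yl)methyl]benzoyl}oxy)-6-[(2-heptyl-1,3-dioxolan-2-yl)methyl]-2-hydroxybenzoate | CCCCCCCC1(Cc2cc(OCc3ccccc3)cc(OCc3ccccc3)c2C(=O)Oc2cc(O)c(C(=O)OC)c(CC3(CCCCCCC)OCCO3)c2)OCCO1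
F5 | step 9 | methyl 4-{[2,4-bis(benzyloxy)-6-(2-oxononyl)benzoyl]oxy}-2-hydroxy-6-(2-oxononyl)benzoate | CCCCCCCC(=O)Cc1cc(OCc2ccccc2)cc(OCc2ccccc2)c1C(=O)Oc1cc(O)c(C(=O)OC)c(CC(=O)CCCCCCC)c1
F6 | step 8 | 4-(2-heptyl-1,3-dioxolan-2-yl)but-2-ynoyl chloride | CCCCCCCC1(CC#CC(=O)Cl)OCCO1
F7 | step 10 | methyl 4-({2-[(2-heptyl-1,3-dioxolan-2-yl)methyl]-4,6-dihydroxybenzoyl}oxy)-6-[(2-heptyl-1,3-dioxolan-2-yl)methyl]-2-hydroxybenzoate | CCCCCCCC1(Cc2cc(O)cc(O)c2C(=O)Oc2cc(O)c(C(=O)OC)c(CC3(CCCCCCC)OCCO3)c2)OCCO1
F8 | step 3 | 2-heptyl-2-(prop-2-yn-1-yl)-1,3-dioxolane | CCCCCCCC1(CC#C)OCCO1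
F9 | step 5 | lithium 4-(2-heptyl-1,3-dioxolan-2-yl)but-2-ynoate | CCCCCCCC1(CC#CC(=O)[O-])OCCO1.[Li+]
A1 | alternative 1 | (E)-5-(2-heptyl-1,3-dioxolan-2-yl)pent-3-en-2-one | CCCCCCCC1(C/C=C/C(C)=O)OCCO1
A2 | alternative 1 | dimethyl malonate | COC(=O)CC(=O)OC
A3 | alternative 1 | methyl 6-[(2-heptyl-1,3-dioxolan-2-yl)methyl]-2,4-dioxocyclohexane-1-carboxylate (racemic, trans isomer drawn as one enantiomer) | CCCCCCCC1(C[C@@H]2CC(=O)CC(=O)[C@H]2C(=O)OC)OCCO1
A4 | alternative 2 | 3,5-bis(benzyloxy)-2-(trimethylsilyl)phenyl trifluoromethanesulfonate | C[Si](C)(C)c1c(OCc2ccccc2)cc(OCc2ccccc2)cc1OS(=O)(=O)C(F)(F)F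
A5 | alternative 2 | dimethyl 3,5-bis(benzyloxy)homophthalate | COC(=O)Cc1cc(OCc2ccccc2)cc(OCc2ccccc2)c1C(=O)OC
A6 | alternative 3 | methyl 4-{[8-(2-heptyl-1,3-dioxolan-2-yl)-3,5,7-trioxooctanoyl]oxy}-6-[(2-heptyl-1,3-dioxolan-2-yl)methyl]-2-hydroxybenzoate | CCCCCCCC1(CC(=O)CC(=O)CC(=O)CC(=O)Oc2cc(O)c(C(=O)OC)c(CC3(CCCCCCC)OCCO3)c2)OCCO1
A7 | alternative 3 | methyl 4-({2-[(2-heptyl-1,3-dioxolan-2-yl)methyl]-4,6-dihydroxybenzoyl}oxy)-6-[(2-heptyl-1,3-dioxolan-2-yl)methyl]-2-hydroxybenzoate | CCCCCCCC1(Cc2cc(O)cc(O)c2C(=O)Oc2cc(O)c(C(=O)OC)c(CC3(CCCCCCC)OCCO3)c2)OCCO1
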